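## Structural features

The target 11 is 3-(3,4-dihydroxy-5-methoxyphenyl)propyl octadecanoate: one benzene ring (ring A) and two chains, with no further ring. Ring A carries three adjacent oxygen substituents, free hydroxyls at C3 and C4 and a methoxy group at C5, and at C1 a saturated three-carbon tether (Cα benzylic, Cβ, Cγ) whose terminal carbon Cγ is bound to the alkyl oxygen of an unbranched C18 ester. There is no stereocentre and no configured double bond, so stereocontrol does not arise. The fragile groups are the electron-rich catechol, which oxidises to an ortho-quinone in air (above all when deprotonated), and the primary alkyl ester, which rules out strongly basic or nucleophilic conditions late in the route. The real difficulty is chemoselectivity and ordering: three oxygens (two phenolic, one aliphatic) must be told apart so that only the oxygen on Cγ is acylated, the tether must end exactly in that oxygen, and the catechol must be unveiled last without harming the ester. The key step exploits the fact that Cγ lies exactly one carbon beyond the two carbons (Cα, Cβ) of a vinyl group on C1 of ring A. Cγ can therefore arrive as carbon monoxide across that vinyl group, forming the Cβ–Cγ bond at the aldehyde oxidation level, one hydride reduction from the esterified alcohol; the step has to overcome the inherent preference of vinylarenes for the branched aldehyde.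

## Logic of the disconnections

11 to 10. The two phenolic O–H bonds of 11 are traced back to two O–CH2Ph bonds, so the last forward operation cleaves two benzylic C–O bonds. The cut is placed here because the free catechol would not survive base, ylide or acylating agent, and because 10 and everything before it are then ordinary, air-stable ethers. The demand on the forward step is that hydrogenolysis removes both benzyl groups under neutral conditions while the ester C–O bond, three carbons away from ring A and neither benzylic nor allylic, stays intact.

10 to 8 and 9. The acyl C–O bond of the ester is cut. This is the obvious polar disconnection; it removes the eighteen-carbon chain as purchasable 9 and leaves the small aryl propanol 8. The forward step must acylate one hydroxyl only, which is guaranteed because 8 has a single free hydroxyl.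

8 to 7. The C–H bond on Cγ made by hydride addition is cut, raising Cγ to the aldehyde level. The reason is that this is the oxidation level at which a carbonylation delivers the carbon. The forward step needs only a mild hydride donor that ignores aryl ethers.

7 to 5 and 6. The Cβ–Cγ bond is cut, together with the Cα–H bond formed in the same event. Cγ is a lone carbon at the aldehyde level, so its natural source is 6 plus hydrogen. The cut exposes vinylarene 5, in which every ring oxygen is already in place, and the forward assembly of three components wastes no atom. The forward step must place the formyl group on the terminal carbon against the intrinsic branched preference of vinylarenes, must not simply hydrogenate the alkene, and must leave the benzyl ethers as spectators.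

5 to 2 and 3 (through 4). The Cα=Cβ double bond is cut by carbonyl olefination logic. Cβ then comes from 3 by way of 4, and the aromatic part falls back to aldehyde 2, whose formyl carbon becomes Cα. The forward step must methylenate an electron-rich, non-enolisable aldehyde completely, and phosphorus residues must be removed thoroughly because they would interfere with the rhodium step.

2 to 1. The two O–CH2Ph bonds are cut. Compound 1 already holds the complete 3,4-dihydroxy-5-methoxy pattern and the carbon that becomes Cα, so no aromatic substitution chemistry is needed. The forward step must alkylate both phenols exhaustively with exclusion of air. Benzyl is chosen because it tolerates ylide, rhodium hydride, borohydride and acyl chloride and leaves under neutral hydrogenolysis.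

## Other disconnections considered

Alternative 1: The cut is the aryl C–O bond of the hydroxyl at C3 of ring A, made last on a substrate that already carries tether and ester. In the forward direction 3-(4-hydroxy-3-methoxyphenyl)propan-1-ol A1 would be acylated selectively at its aliphatic hydroxyl to give 3-(4-hydroxy-3-methoxyphenyl)propyl stearate A2. A2 would then be oxidised with two equivalents of the radical salt (KSO3)2NO. Hydrogen abstraction would give the phenoxyl radical, a second nitrosodisulfonate radical would couple at the only unsubstituted ortho carbon (the para position is blocked by the tether), and loss of the imidodisulfonate fragment would give the ortho-quinone 3-(5-methoxy-3,4-dioxocyclohexa-1,5-dien-1-yl)propyl stearate A3. Reduction of A3 with Na2S2O4 would give 11.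
- In favour: the site of oxidation is fixed by the substitution pattern of A2 and needs no catalyst control. On this point the alternative is better than the chosen plan, whose regiochemistry rests on a ligand. No protecting group is used, and three steps stand against six, so it is clearly better in step economy.
- Against: A3 is a 4-alkyl ortho-quinone with benzylic hydrogens, a class prone to tautomerise to quinone methides, to dimerise and to add nucleophiles. The oxidant is a water-soluble inorganic radical and A2 is a wax, so the reaction must cross a phase boundary. The solid oxidant is also unreliable on storage. Acylating A1 at the alcohol beside a free phenol is itself a selectivity problem, which the chosen plan avoids by benzylation.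
- Comparison: structurally the alternative keeps the carbon skeleton of A1 and adds only one oxygen, while the chosen plan builds the tether from C1 units. Mechanistically it spends a stoichiometric radical oxidation and a reduction to install one hydroxyl, whereas the chosen key step is a catalytic C–C bond formation with full atom economy. It is shorter but hinges on a labile intermediate; the chosen plan is longer but passes only through stable ethers and esters.

Alternative 2: The cut is the bond between Cα and Cβ, made as a C=C bond. In the forward direction 1,2-bis(tert-butyldimethylsilyloxy)-3-methoxy-5-vinylbenzene A4 and allyl stearate A5 would undergo cross-metathesis with the second-generation Hoveyda–Grubbs catalyst RuCl2(H2IMes)(=CH-C6H4-2-OiPr). Cycloaddition and cycloreversion through ruthenacyclobutanes would give (E)-3-[3,4-bis(tert-butyldimethylsilyloxy)-5-methoxyphenyl]allyl stearate A6, the two terminal CH2 groups leaving as a volatile alkene. Saturation of the alkene of A6 and desilylation would follow.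
- In favour: the route is convergent and the ester is already present in A5, so no separate reduction and acylation are needed. No pressurised CO is required. There is no regiochemical question at all, which is better than the chosen key step, and the alkene geometry is irrelevant because the alkene is hydrogenated afterwards. Five steps from 1 stand against six, a slight gain if A5 is bought and parity if it has to be made.
- Against: self-metathesis of A4 and of A5 would compete, so one partner must be used in excess. The carbon installed by methylenation is thrown away again. A6 is a cinnamyl ester on an electron-rich ring, and its hydrogenation risks allylic C–O hydrogenolysis that would cut off the acyl chain; the chosen plan never contains an allylic or benzylic ester. Catechol silyl ethers are labile, and fluoride deprotection would generate a catecholate next to an ester unless buffered.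
- Comparison: structurally both plans pass through a vinylarene derived from the same aldehyde 1. Mechanistically both are catalytic C–C bond formations, but hydroformylation adds exactly the one missing carbon, whereas metathesis exchanges alkylidene halves and discards two carbons.

Alternative 3: The cut is the alkyl C–O bond of the ester at Cγ. In the forward direction 5-allyl-1,2-bis(benzyloxy)-3-methoxybenzene A7 and stearic acid A8 would react with Pd(OAc)2, the bis-sulfoxide ligand PhS(O)CH2CH2S(O)Ph and 1,4-benzoquinone. Divalent palladium would cleave an allylic C–H bond to give a 1-aryl-π-allyl complex, the carboxylate would attack the terminus remote from ring A to give the conjugated (E)-3-[3,4-bis(benzyloxy)-5-methoxyphenyl]allyl stearate A9, and the quinone would reoxidise zerovalent palladium. A single hydrogenation over Pd/C would then be asked to saturate the alkene and remove both benzyl groups.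
- In favour: A8 is used directly without an acid chloride, and the ester and the position of its oxygen are set in one C–H functionalisation. Conjugation with ring A favours the linear ester. Two steps from A7 stand against four from 5, which is better on paper.
- Against: A7 derives from 5-allyl-3-methoxybenzene-1,2-diol A10, which is not a commodity and needs several steps itself, so counted from purchasable materials the plan is at best equal. The sulfoxide system is best known for branched esters from simple terminal alkenes, so the linear outcome depends on outer-sphere attack. Migration of the alkene into conjugation through palladium hydrides and Wacker-type oxidation would compete, and waxy A8 in excess complicates purification. A9 carries the same risk of allylic hydrogenolysis as in alternative 2, here in the very step that must also liberate the catechol.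
- Comparison: structurally the carbon skeleton is complete in A7 and only a C–O bond is formed, while the chosen plan builds the skeleton from commodity C1 pieces. Mechanistically both plans depend on catalyst-controlled regiochemistry and are equal on that point. The alternative first raises the oxidation level and must then reduce it again, whereas hydroformylation delivers Cγ at the aldehyde level directly.

Key step: step 3

Assumption: syngas is used as a 1:1 mixture of CO and H2; only its CO component is numbered (6), because H2 contributes hydrogen atoms only.

Step 1
Reactants: 1 3,4-dihydroxy-5-methoxybenzaldehyde
Product: 2 3,4-bis(benzyloxy)-5-methoxybenzaldehyde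
Conditions: BnBr, K2CO3, DMF, 60 °C, N2
Reagents that add atoms: benzyl bromide, BrCc1ccccc1
Why: Williamson ether synthesis; K2CO3 deprotonates both phenols of 1 and the phenoxides displace bromide from benzyl bromide by SN2. The aldehyde is not enolisable and is untouched, and exclusion of air keeps the catecholate from oxidising.

Step 2
Reactants: 2 3,4-bis(benzyloxy)-5-methoxybenzaldehyde; 3 methyltriphenylphosphonium bromide
Product: 5 1,2-bis(benzyloxy)-3-methoxy-5-vinylbenzene, via methylenetriphenylphosphorane 4 (not isolated)
Conditions: KOtBu, THF, 0 °C to rt
Reagents that add atoms: none
Why: Wittig olefination; KOtBu converts 3 into the non-stabilised ylide 4, which adds to aldehyde 2 to give an oxaphosphetane that collapses to the terminal alkene and Ph3P=O. The benzyl ethers are inert, and the product should be filtered through silica and stored cold so that no phosphorus residue reaches step 3.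

Step 3
Reactants: 5 1,2-bis(benzyloxy)-3-methoxy-5-vinylbenzene; 6 carbon monoxide
Product: 7 3-[3,4-bis(benzyloxy)-5-methoxyphenyl]propanal
Conditions: Rh(acac)(CO)2 (1 mol%), BISBI [2,2'-bis(diphenylphosphinomethyl)-1,1'-biphenyl] (3 mol%), CO/H2 (1:1, 5 bar), toluene, 100 °C
Reagents that add atoms: none
Why: Under syngas Rh(acac)(CO)2 and BISBI should form the trigonal-bipyramidal hydride HRh(CO)2(BISBI) of monovalent rhodium, in which the wide-bite-angle diphosphine spans two equatorial sites. Loss of one CO lets the vinyl group of 5 coordinate; hydride migration to the benzylic carbon gives the linear 2-arylethyl rhodium species, whereas migration to the terminal carbon gives the branched 1-arylethyl species, which is stabilised as an η3-benzyl. At about 100 °C and a few bar of CO the branched alkyl is expected to revert to the alkene hydride by beta-hydride elimination faster than CO traps it, while the crowded bis-equatorial pocket favours the slimmer linear alkyl, so the flux should pass through the linear acyl. CO insertion (6 supplies the new carbon), oxidative addition of H2 to give a trivalent rhodium dihydride and reductive elimination then release 7 and regenerate the hydride. The closest known reaction type is the linear-selective rhodium hydroformylation of styrenes with wide-bite-angle chelating phosphines. No ring is closed and no stereocentre is created. The selectivity needed is linear over branched regiochemistry and carbonylation over plain hydrogenation; it is secured mainly by ligand, temperature and low CO pressure, helped by the substrate, which has no allylic hydrogen (no alkene isomers can form), no ortho substituent, and a para-benzyloxy donor that weakens the benzylic rhodium–carbon bond. The benzyl and methyl ethers do not react with the rhodium hydride.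

Step 4
Reactants: 7 3-[3,4-bis(benzyloxy)-5-methoxyphenyl]propanal
Product: 8 3-[3,4-bis(benzyloxy)-5-methoxyphenyl]propan-1-ol
Conditions: NaBH4, MeOH/THF, 0 °C
Reagents that add atoms: none
Why: Hydride reduction of an aldehyde to the primary alcohol; aryl ethers are inert to NaBH4 and no other reducible group is present. Prompt reduction also removes the aldehyde before it can oxidise in air or undergo aldol reaction.

Step 5
Reactants: 8 3-[3,4-bis(benzyloxy)-5-methoxyphenyl]propan-1-ol; 9 stearoyl chloride (octadecanoyl chloride)
Product: 10 3-[3,4-bis(benzyloxy)-5-methoxyphenyl]propyl stearate
Conditions: pyridine, DMAP (cat.), CH2Cl2, 0 °C to rt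
Reagents that add atoms: none
Why: Acylation of a primary alcohol by an acid chloride through the N-acylpyridinium ion (nucleophilic catalysis by DMAP). Both phenols are masked, so the tether hydroxyl is the only nucleophile.

Step 6
Reactants: 10 3-[3,4-bis(benzyloxy)-5-methoxyphenyl]propyl stearate
Product: 11 3-(3,4-dihydroxy-5-methoxyphenyl)propyl stearate (target, no stereocentre)
Conditions: H2 (1 atm), 10% Pd/C, THF/EtOAc, rt; filtration under Ar
Reagents that add atoms: none
Why: Catalytic hydrogenolysis of aryl benzyl ethers on Pd/C cleaves the two benzylic C–O bonds and releases toluene. The ester alkyl C–O bond is three carbons from ring A, neither benzylic nor allylic, and should survive; the neutral, base-free medium and work-up under argon protect the catechol.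

## Compound list

1 | 3,4-dihydroxy-5-methoxybenzaldehyde | COc1cc(C=O)cc(O)c1O | starting material
2 | 3,4-bis(benzyloxy)-5-methoxybenzaldehyde | O=Cc1cc(OCc2ccccc2)c(OCc2ccccc2)c(OC)c1 | intermediate
3 | methyltriphenylphosphonium bromide | C[P+](c1ccccc1)(c1ccccc1)c1ccccc1.[Br-] | starting material
4 | methylenetriphenylphosphorane (formed in the flask, not isolated) | C=P(c1ccccc1)(c1ccccc1)c1ccccc1 | intermediate
5 | 1,2-bis(benzyloxy)-3-methoxy-5-vinylbenzene | C=Cc1cc(OCc2ccccc2)c(OCc2ccccc2)c(OC)c1 | intermediate
6 | carbon monoxide | [C-]#[O+] | starting material
7 | 3-[3,4-bis(benzyloxy)-5-methoxyphenyl]propanal | O=CCCc1cc(OCc2ccccc2)c(OCc2ccccc2)c(OC)c1 | intermediate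
8 | 3-[3,4-bis(benzyloxy)-5-methoxyphenyl]propan-1-ol | OCCCc1cc(OCc2ccccc2)c(OCc2ccccc2)c(OC)c1 | intermediate
9 | stearoyl chloride (octadecanoyl chloride) | CCCCCCCCCCCCCCCCCC(=O)Cl | starting material
10 | 3-[3,4-bis(benzyloxy)-5-methoxyphenyl]propyl stearate | CCCCCCCCCCCCCCCCCC(=O)OCCCc1cc(OCc2ccccc2)c(OCc2ccccc2)c(OC)c1 | intermediate
11 | 3-(3,4-dihydroxy-5-methoxyphenyl)propyl stearate (achiral) | CCCCCCCCCCCCCCCCCC(=O)OCCCc1cc(O)c(O)c(OC)c1 | target

## Step count and least certain steps

Total step count: 6. Longest linear sequence: 6 steps (1, 2, 5, 7, 8, 10, 11).

Step 3 (key step). The most likely failure is loss of regiocontrol: hydride delivery to the terminal alkene carbon, followed by CO capture of the benzylic rhodium alkyl before it can revert, which the η3-benzyl stabilisation encourages. Simple hydrogenation of the vinyl group and thermal oligomerisation of the electron-rich styrene at the temperature needed for reversibility are secondary risks. A more crowded chelating phosphine of the same family would be the first adjustment. The fallback that changes the approach sets out from 2 and comes back at 8: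
- Horner–Wadsworth–Emmons olefination of 2 with triethyl phosphonoacetate (NaH, THF, 0 °C) should give ethyl (E)-3-[3,4-bis(benzyloxy)-5-methoxyphenyl]acrylate F1.
- Homogeneous hydrogenation of the conjugated alkene with H2 and RhCl(PPh3)3 in benzene/EtOH, conditions that leave benzyl ethers alone, should give ethyl 3-[3,4-bis(benzyloxy)-5-methoxyphenyl]propanoate F2.
- LiAlH4 in THF at 0 °C should reduce the ester to 8.

This replaces steps 2 to 4 by three steps of classical chemistry, so the step count is unchanged, and it has no regiochemical question.

Step 6. The most likely failures are incomplete hydrogenolysis and air oxidation of the freed catechol. The C4 benzyl ether is flanked on both sides and the waxy substrate may coat the catalyst, and the catechol is exposed during filtration and concentration. The fallback sets out from 8 and comes back at 11, changing both the order of events and the mode of acylation: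
- Hydrogenolysis of 8 (H2, Pd/C, EtOH) should give the small, polar 5-(3-hydroxypropyl)-3-methoxybenzene-1,2-diol F3.
- Immobilised Candida antarctica lipase B with vinyl stearate (CCCCCCCCCCCCCCCCCC(=O)OC=C) in tert-butyl methyl ether at 40 °C should acylate only the aliphatic primary hydroxyl, because lipases of this type leave phenols untouched.

No ester is then ever exposed to palladium, and the target is formed under neutral conditions in the last operation. Step 5 is replaced as well, so the count stays at six.

Step 2. The most likely failures are carry-over of phosphorus by-products into the rhodium step, where traces of a monodentate phosphine would compete with the chelating ligand and erode regiocontrol, and oligomerisation of the electron-rich styrene on acidic silica or on storage. The fallback sets out from 2 and comes back at 5 by a phosphorus-free Peterson olefination: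
- Addition of Me3SiCH2MgCl to 2 in THF at 0 °C should give racemic 1-[3,4-bis(benzyloxy)-5-methoxyphenyl]-2-(trimethylsilyl)ethan-1-ol F4.
- KH in THF should trigger syn-elimination of the silanolate to give 5.

The silicon by-product is volatile, so contact of 5 with silica can be kept to a minimum.

## Further compounds

F1 | step 3 | ethyl (E)-3-[3,4-bis(benzyloxy)-5-methoxyphenyl]acrylate | CCOC(=O)/C=C/c1cc(OCc2ccccc2)c(OCc2ccccc2)c(OC)c1
F2 | step 3 | ethyl 3-[3,4-bis(benzyloxy)-5-methoxyphenyl]propanoate | CCOC(=O)CCc1cc(OCc2ccccc2)c(OCc2ccccc2)c(OC)c1
F3 | step 6 | 5-(3-hydroxypropyl)-3-methoxybenzene-1,2-diol | COc1cc(CCCO)cc(O)c1O
F4 | step 2 | 1-[3,4-bis(benzyloxy)-5-methoxyphenyl]-2-(trimethylsilyl)ethan-1-ol (racemic) | C[Si](C)(C)CC(O)c1cc(OCc2ccccc2)c(OCc2ccccc2)c(OC)c1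
A1 | alternative 1 | 3-(4-hydroxy-3-methoxyphenyl)propan-1-ol | COc1cc(CCCO)ccc1O
A2 | alternative 1 | 3-(4-hydroxy-3-methoxyphenyl)propyl stearate | CCCCCCCCCCCCCCCCCC(=O)OCCCc1ccc(O)c(OC)c1
A3 | alternative 1 | 3-(5-methoxy-3,4-dioxocyclohexa-1,5-dien-1-yl)propyl stearate | CCCCCCCCCCCCCCCCCC(=O)OCCCC1=CC(=O)C(=O)C(OC)=C1
A4 | alternative 2 | 1,2-bis(tert-butyldimethylsilyloxy)-3-methoxy-5-vinylbenzene | C=Cc1cc(O[Si](C)(C)C(C)(C)C)c(O[Si](C)(C)C(C)(C)C)c(OC)c1
A5 | alternative 2 | allyl stearate | CCCCCCCCCCCCCCCCCC(=O)OCC=C
A6 | alternative 2 | (E)-3-[3,4-bis(tert-butyldimethylsilyloxy)-5-methoxyphenyl]allyl stearate | CCCCCCCCCCCCCCCCCC(=O)OC/C=C/c1cc(O[Si](C)(C)C(C)(C)C)c(O[Si](C)(C)C(C)(C)C)c(OC)c1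
A7 | alternative 3 | 5-allyl-1,2-bis(benzyloxy)-3-methoxybenzene | C=CCc1cc(OCc2ccccc2)c(OCc2ccccc2)c(OC)c1
A8 | alternative 3 | stearic acid | CCCCCCCCCCCCCCCCCC(=O)O
A9 | alternative 3 | (E)-3-[3,4-bis(benzyloxy)-5-methoxyphenyl]allyl stearate | CCCCCCCCCCCCCCCCCC(=O)OC/C=C/c1cc(OCc2ccccc2)c(OCc2ccccc2)c(OC)c1
A10 | alternative 3 | 5-allyl-3-methoxybenzene-1,2-diol | C=CCc1cc(O)c(O)c(OC)c1
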